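**Strategy**

Everything rests on cutting the O4–C4a bond of the 1,4-benzodioxane. O4 links the benzylic carbon C3 to ring A at C4a, so this bond can be made as an aryl–oxygen bond by palladium catalysis, leaving every bond at the carbinol carbons C2 and C3 intact. In one operation the key step closes the dioxane ring and turns an open-chain syn (1S,2S) array into the trans (2S,3S) ring with retention at both centres. Its precursor is a 2-aryloxy-1-(3,4,5-trimethoxyphenyl)propane-1,3-diol from an Evans syn glycolate aldol, with the primary hydroxyl silylated and ring A carrying bromine at the future C4a, a MOM ether at C8 and a dioxolane-masked formyl group at C6.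

Key step: step 9

Remark: benzodioxane locants are O1, C2 (bears CH2OH), C3 (bears the aryl group), O4, C4a, C5 to C8, C8a, with the side chain at C6 and the hydroxyl at C8; methyl bromoacetate is taken as the commercial form of the bromoacetic acid unit.

**Route**

Step 1
Reactants: 1 3-bromo-4,5-dihydroxybenzaldehyde; 2 methyl bromoacetate
Product: 3 methyl 2-(2-bromo-4-formyl-6-hydroxyphenoxy)acetate
Conditions: NaHCO3 (1.1 equiv), DMF, rt → 40 °C
Reagents that add atoms: none
Why: Williamson ether synthesis under mono-deprotonation, in which the hydroxyl para to the formyl group (and ortho to bromine) is the more acidic, so one equivalent of weak base generates and alkylates only that phenoxide, while the mild conditions keep the neighbouring phenol protonated and slow to lactonise onto the ester.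

Step 2
Reactants: 3 methyl 2-(2-bromo-4-formyl-6-hydroxyphenoxy)acetate
Product: 4 methyl 2-[2-bromo-4-formyl-6-(methoxymethoxy)phenoxy]acetate
Conditions: MOMCl (1.5 equiv), iPr2NEt (2 equiv), CH2Cl2, 0 °C → rt
Reagents that add atoms: chloromethyl methyl ether (MOMCl), COCCl
Why: Alkylation of the remaining phenol with an alpha-chloro ether (MOM protection) under amine base is fast at low temperature and touches neither the ester nor the aldehyde.

Step 3
Reactants: 4 methyl 2-[2-bromo-4-formyl-6-(methoxymethoxy)phenoxy]acetate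
Product: 5 2-[2-bromo-4-formyl-6-(methoxymethoxy)phenoxy]acetic acid
Conditions: LiOH·H2O (1.5 equiv), THF/H2O, 0 °C; then cold 1 M HCl to pH 3
Reagents that add atoms: lithium hydroxide, [Li+].[OH-]
Why: Saponification of an aryloxyacetate, activated by its alpha oxygen, is fast at 0 °C, where the non-enolisable aldehyde, the aryl bromide and the MOM ether are inert, and the brief cold acidification does not cleave the MOM ether.

Step 4
Reactants: 5 2-[2-bromo-4-formyl-6-(methoxymethoxy)phenoxy]acetic acid; 6 (R)-4-benzyl-1,3-oxazolidin-2-one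
Product: 9 (R)-4-benzyl-3-{2-[2-bromo-4-formyl-6-(methoxymethoxy)phenoxy]acetyl}-1,3-oxazolidin-2-one, via mixed pivalic anhydride 7 (not isolated), via lithium oxazolidinide 8 (not isolated)
Conditions: 5, PivCl, Et3N, THF, −78 → 0 °C; separately 6, n-BuLi, THF, −78 °C; combine at −78 °C, then 0 °C; NH4Cl (aq)
Reagents that add atoms: none
Why: N-Acylation of an Evans oxazolidinone through the mixed pivalic anhydride, in which the preformed N-lithio anion attacks the unhindered aryloxyacetyl carbonyl irreversibly at −78 °C, whereas any addition to the aldehyde is reversible and n-BuLi never meets the aryl bromide.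

Step 5
Reactants: 9 (R)-4-benzyl-3-{2-[2-bromo-4-formyl-6-(methoxymethoxy)phenoxy]acetyl}-1,3-oxazolidin-2-one
Product: 10 (R)-4-benzyl-3-{2-[2-bromo-4-(1,3-dioxolan-2-yl)-6-(methoxymethoxy)phenoxy]acetyl}-1,3-oxazolidin-2-one
Conditions: (TMSOCH2)2 (2 equiv), TMSOTf (5 mol%), CH2Cl2, −78 → −20 °C; pyridine quench
Reagents that add atoms: 1,2-bis(trimethylsilyloxy)ethane, C[Si](C)(C)OCCO[Si](C)(C)C
Why: Noyori acetalisation, in which catalytic TMSOTf transfers ethylene glycol from its bis-silyl ether to the aldehyde under aprotic conditions at low temperature, is driven by formation of hexamethyldisiloxane and spares the aryl MOM ether and the imide.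

Step 6
Reactants: 10 (R)-4-benzyl-3-{2-[2-bromo-4-(1,3-dioxolan-2-yl)-6-(methoxymethoxy)phenoxy]acetyl}-1,3-oxazolidin-2-one; 11 3,4,5-trimethoxybenzaldehyde
Product: 14 (4R)-4-benzyl-3-[(2R,3S)-2-[2-bromo-4-(1,3-dioxolan-2-yl)-6-(methoxymethoxy)phenoxy]-3-hydroxy-3-(3,4,5-trimethoxyphenyl)propanoyl]-1,3-oxazolidin-2-one, via Z boron enolate 12 (not isolated), via boron aldolate 13 (not isolated)
Conditions: Bu2BOTf (1.2 equiv), Et3N (1.5 equiv), CH2Cl2, −78 → 0 °C; 11, −78 → 0 °C; pH 7 buffer, MeOH, 30% H2O2, 0 °C
Reagents that add atoms: none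
Why: Evans syn aldol reaction, in which soft enolisation gives the Z boron enolate that reacts through a closed Zimmerman–Traxler chair on the face opposite the benzyl group of the R auxiliary, setting C2 as R and C3 as S (the syn array that becomes 1S,2S after reduction), while the excess amine keeps the boron Lewis acid from opening the dioxolane.

Step 7
Reactants: 14 (4R)-4-benzyl-3-[(2R,3S)-2-[2-bromo-4-(1,3-dioxolan-2-yl)-6-(methoxymethoxy)phenoxy]-3-hydroxy-3-(3,4,5-trimethoxyphenyl)propanoyl]-1,3-oxazolidin-2-one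
Product: 15 (1S,2S)-2-[2-bromo-4-(1,3-dioxolan-2-yl)-6-(methoxymethoxy)phenoxy]-1-(3,4,5-trimethoxyphenyl)propane-1,3-diol
Conditions: LiBH4 (2.5 equiv), MeOH (2.5 equiv), THF, 0 °C; NH4Cl (aq)
Reagents that add atoms: none
Why: Reductive cleavage of the N-acyl oxazolidinone with LiBH4 delivers hydride to the exocyclic carbonyl and reduces the released aldehyde at once, so neither carbinol centre is touched (the descriptor at C2 changes only through the priority rules) and the bromide, acetal and MOM ether are inert.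

Step 8
Reactants: 15 (1S,2S)-2-[2-bromo-4-(1,3-dioxolan-2-yl)-6-(methoxymethoxy)phenoxy]-1-(3,4,5-trimethoxyphenyl)propane-1,3-diol
Product: 16 (1S,2S)-2-[2-bromo-4-(1,3-dioxolan-2-yl)-6-(methoxymethoxy)phenoxy]-3-[(tert-butyldimethylsilyl)oxy]-1-(3,4,5-trimethoxyphenyl)propan-1-ol
Conditions: TBSCl (1.1 equiv), imidazole (2.2 equiv), CH2Cl2, 0 °C
Reagents that add atoms: tert-butyldimethylsilyl chloride (TBSCl), CC(C)(C)[Si](C)(C)Cl
Why: Silylation with a bulky chlorosilane and imidazole discriminates the primary from the hindered secondary benzylic hydroxyl, leaving only the latter free for the ring closure.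

Step 9
Reactants: 16 (1S,2S)-2-[2-bromo-4-(1,3-dioxolan-2-yl)-6-(methoxymethoxy)phenoxy]-3-[(tert-butyldimethylsilyl)oxy]-1-(3,4,5-trimethoxyphenyl)propan-1-ol
Product: 17 tert-butyl{[(2S,3S)-6-(1,3-dioxolan-2-yl)-8-(methoxymethoxy)-3-(3,4,5-trimethoxyphenyl)-2,3-dihydro-1,4-benzodioxin-2-yl]methoxy}dimethylsilane (trans)
Conditions: Pd(OAc)2 (5 mol%), 2-(di-tert-butylphosphino)-1,1'-binaphthyl (6 mol%), Cs2CO3 (1.5 equiv), degassed toluene, 70 °C
Reagents that add atoms: none
Why: Zerovalent palladium, formed in the flask from Pd(OAc)2 and the phosphine, inserts into the C4a–Br bond, Cs2CO3 deprotonates the coordinated C3 hydroxyl to give a seven-membered aryl(alkoxo) chelate of divalent palladium, and carbon–oxygen reductive elimination releases the dioxane (an intramolecular Buchwald–Hartwig-type aryl etherification, a reaction type known for secondary alcohols and for 2-substituted 1,4-benzodioxanes). The six-membered ring is thus closed by O4–C4a bond formation through reductive elimination from that palladacycle, not by substitution at carbon. No stereocentre is created, because neither the C2–O1 nor the C3–O4 bond is broken, so the (1S,2S) syn array is carried over unchanged as the trans (2S,3S) ring. The selectivity needed is reductive elimination over beta-hydride elimination of the benzylic alkoxide (which would give the ketone and the debrominated arene), and the bulky, electron-rich di-tert-butylbiaryl ligand together with the chelate geometry favours the former. Site selectivity is built into 16, since only one hydroxyl is free and the single bromine sits ortho to the tether oxygen, which fixes O4 at C4a.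

Step 10
Reactants: 17 tert-butyl{[(2S,3S)-6-(1,3-dioxolan-2-yl)-8-(methoxymethoxy)-3-(3,4,5-trimethoxyphenyl)-2,3-dihydro-1,4-benzodioxin-2-yl]methoxy}dimethylsilane
Product: 18 (2S,3S)-8-hydroxy-2-(hydroxymethyl)-3-(3,4,5-trimethoxyphenyl)-2,3-dihydro-1,4-benzodioxine-6-carbaldehyde
Conditions: 3 M HCl (aq)/THF (1:2), 45 °C
Reagents that add atoms: water, O
Why: Acid-catalysed hydrolysis removes the dioxolane, the MOM acetal and the primary silyl ether in one pot, while the aryl ether bonds of the dioxane are not cleaved under these conditions and the trans arrangement, being also the more stable one, is kept.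

Step 11
Reactants: 18 (2S,3S)-8-hydroxy-2-(hydroxymethyl)-3-(3,4,5-trimethoxyphenyl)-2,3-dihydro-1,4-benzodioxine-6-carbaldehyde; 19 (triphenylphosphoranylidene)acetaldehyde
Product: 20 (E)-3-[(2S,3S)-8-hydroxy-2-(hydroxymethyl)-3-(3,4,5-trimethoxyphenyl)-2,3-dihydro-1,4-benzodioxin-6-yl]prop-2-enal (target)
Conditions: 19 (1.3 equiv), THF/toluene, 75 °C
Reagents that add atoms: none
Why: Wittig olefination with a stabilised formyl ylide is E-selective through reversible oxaphosphetane formation, tolerates the free phenol and alcohol, and a small excess of ylide at moderate temperature limits a second homologation of the enal.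

**Compound list**

1 | 3-bromo-4,5-dihydroxybenzaldehyde | O=Cc1cc(O)c(O)c(Br)c1 | starting material
2 | methyl bromoacetate | COC(=O)CBr | starting material
3 | methyl 2-(2-bromo-4-formyl-6-hydroxyphenoxy)acetate | COC(=O)COc1c(O)cc(C=O)cc1Br | intermediate
4 | methyl 2-[2-bromo-4-formyl-6-(methoxymethoxy)phenoxy]acetate | COC(=O)COc1c(OCOC)cc(C=O)cc1Br | intermediate
5 | 2-[2-bromo-4-formyl-6-(methoxymethoxy)phenoxy]acetic acid | OC(=O)COc1c(OCOC)cc(C=O)cc1Br | intermediate
6 | (R)-4-benzyl-1,3-oxazolidin-2-one | O=C1N[C@H](Cc2ccccc2)CO1 | starting material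
7 | 2-[2-bromo-4-formyl-6-(methoxymethoxy)phenoxy]acetic pivalic anhydride | CC(C)(C)C(=O)OC(=O)COc1c(OCOC)cc(C=O)cc1Br | intermediate (not isolated)
8 | lithium salt (N-lithio derivative) of (R)-4-benzyl-1,3-oxazolidin-2-one | [Li+].O=C1[N-][C@H](Cc2ccccc2)CO1 | intermediate (not isolated)
9 | (R)-4-benzyl-3-{2-[2-bromo-4-formyl-6-(methoxymethoxy)phenoxy]acetyl}-1,3-oxazolidin-2-one | O=C(COc1c(OCOC)cc(C=O)cc1Br)N1[C@H](Cc2ccccc2)COC1=O | intermediate
10 | (R)-4-benzyl-3-{2-[2-bromo-4-(1,3-dioxolan-2-yl)-6-(methoxymethoxy)phenoxy]acetyl}-1,3-oxazolidin-2-one | O=C(COc1c(OCOC)cc(C2OCCO2)cc1Br)N1[C@H](Cc2ccccc2)COC1=O | intermediate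
11 | 3,4,5-trimethoxybenzaldehyde | COc1cc(C=O)cc(OC)c1OC | starting material
12 | Z dibutylboron enolate of 10, (R)-4-benzyl-3-{(Z)-2-[2-bromo-4-(1,3-dioxolan-2-yl)-6-(methoxymethoxy)phenoxy]-1-[(dibutylboranyl)oxy]ethenyl}-1,3-oxazolidin-2-one | CCCCB(CCCC)O/C(=C\Oc1c(OCOC)cc(C2OCCO2)cc1Br)N1[C@H](Cc2ccccc2)COC1=O | intermediate (not isolated)
13 | dibutylboron aldolate, the O-dibutylboranyl derivative of 14 at the C3 oxygen, (2R,3S) | COc1cc([C@H](OB(CCCC)CCCC)[C@H](C(=O)N2[C@H](Cc3ccccc3)COC2=O)Oc2c(Br)cc(C3OCCO3)cc2OCOC)cc(OC)c1OC | intermediate (not isolated)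
14 | (4R)-4-benzyl-3-[(2R,3S)-2-[2-bromo-4-(1,3-dioxolan-2-yl)-6-(methoxymethoxy)phenoxy]-3-hydroxy-3-(3,4,5-trimethoxyphenyl)propanoyl]-1,3-oxazolidin-2-one (syn aldol) | COc1cc([C@H](O)[C@H](C(=O)N2[C@H](Cc3ccccc3)COC2=O)Oc2c(Br)cc(C3OCCO3)cc2OCOC)cc(OC)c1OC | intermediate
15 | (1S,2S)-2-[2-bromo-4-(1,3-dioxolan-2-yl)-6-(methoxymethoxy)phenoxy]-1-(3,4,5-trimethoxyphenyl)propane-1,3-diol | COc1cc([C@H](O)[C@H](CO)Oc2c(Br)cc(C3OCCO3)cc2OCOC)cc(OC)c1OC | intermediate
16 | (1S,2S)-2-[2-bromo-4-(1,3-dioxolan-2-yl)-6-(methoxymethoxy)phenoxy]-3-[(tert-butyldimethylsilyl)oxy]-1-(3,4,5-trimethoxyphenyl)propan-1-ol (syn; key-step precursor) | COc1cc([C@H](O)[C@H](CO[Si](C)(C)C(C)(C)C)Oc2c(Br)cc(C3OCCO3)cc2OCOC)cc(OC)c1OC | intermediate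
17 | tert-butyl{[(2S,3S)-6-(1,3-dioxolan-2-yl)-8-(methoxymethoxy)-3-(3,4,5-trimethoxyphenyl)-2,3-dihydro-1,4-benzodioxin-2-yl]methoxy}dimethylsilane (trans; key-step product) | COc1cc([C@@H]2Oc3cc(C4OCCO4)cc(OCOC)c3O[C@H]2CO[Si](C)(C)C(C)(C)C)cc(OC)c1OC | intermediate
18 | (2S,3S)-8-hydroxy-2-(hydroxymethyl)-3-(3,4,5-trimethoxyphenyl)-2,3-dihydro-1,4-benzodioxine-6-carbaldehyde | COc1cc([C@@H]2Oc3cc(C=O)cc(O)c3O[C@H]2CO)cc(OC)c1OC | intermediate
19 | (triphenylphosphoranylidene)acetaldehyde | O=CC=P(c1ccccc1)(c1ccccc1)c1ccccc1 | starting material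
20 | (E)-3-[(2S,3S)-8-hydroxy-2-(hydroxymethyl)-3-(3,4,5-trimethoxyphenyl)-2,3-dihydro-1,4-benzodioxin-6-yl]prop-2-enal | COc1cc([C@@H]2Oc3cc(/C=C/C=O)cc(O)c3O[C@H]2CO)cc(OC)c1OC | target

**Count and risks**

Total step count: 11. Longest linear sequence: 11 steps (1 → 20).

Steps most likely to fail:

Step 9. The benzylic alkoxide on palladium may undergo beta-hydride elimination (oxidation to the ketone with loss of bromine). Oxidative addition into the electron-rich, ortho-alkoxy aryl bromide may also be slow, and base could move the silyl group to the secondary oxygen and expose the primary alkoxide. The fallback closes the ring at the other end of O4. Setting out from 16, Miyaura borylation (B2pin2, PdCl2(dppf), KOAc, 1,4-dioxane, 85 °C) would give the aryl pinacol boronate F1, and oxidation (NaBO3·4H2O, THF/H2O, rt) the phenol F2. Heating F2 with TsOH·H2O in wet 1,4-dioxane at about 70 °C should strip the MOM, silyl and acetal groups and ionise the benzylic alcohol. The 3,4,5-trimethoxybenzyl cation is then captured by either ortho phenol; the two are equivalent because ring A now has a mirror plane through C8a and C6. The reversible closure should settle on the more stable trans ring with C2 untouched, and the route is rejoined at 18.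

Step 11. The enal product may react with a second ylide to give the dienal, or the unprotected phenolic aldehyde may react sluggishly. The fallback uses a masked two-carbon ylide that cannot homologate twice. Setting out from 17, selective hydrolysis of the aryl dioxolane (PPTS, acetone/H2O, 40 °C) would give the protected aldehyde F3. Wittig reaction with (1,3-dioxolan-2-ylmethyl)triphenylphosphonium bromide and KOtBu (THF, 0 °C → rt) would give the vinyl dioxolane F4 as an E/Z mixture. Treatment with 3 M HCl (aq)/THF at 45 °C should then unveil the enal, equilibrate it to the E isomer and remove the MOM and silyl groups, arriving at 20.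

Step 1. Alkylation may also occur at the other hydroxyl or twice, and the free ortho phenol of 3 may lactonise onto the ester. The fallback reverses the order of the two O-functionalisations. Setting out from 1, double deprotonation (NaH, 2.2 equiv, DMF, 0 °C) and one equivalent of MOMCl should functionalise the more nucleophilic phenoxide, the one meta to the formyl group and remote from bromine, to give 3-bromo-4-hydroxy-5-(methoxymethoxy)benzaldehyde F5. Its remaining hydroxyl is then alkylated with 2 (K2CO3, DMF, rt), with no free ortho phenol left to attack the ester, and the route is rejoined at 4.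

**Further compounds**

F1 | step 9 | (1S,2S)-3-[(tert-butyldimethylsilyl)oxy]-2-[4-(1,3-dioxolan-2-yl)-2-(methoxymethoxy)-6-(4,4,5,5-tetramethyl-1,3,2-dioxaborolan-2-yl)phenoxy]-1-(3,4,5-trimethoxyphenyl)propan-1-ol | COc1cc([C@H](O)[C@H](CO[Si](C)(C)C(C)(C)C)Oc2c(B3OC(C)(C)C(C)(C)O3)cc(C3OCCO3)cc2OCOC)cc(OC)c1OC
F2 | step 9 | (1S,2S)-3-[(tert-butyldimethylsilyl)oxy]-2-[4-(1,3-dioxolan-2-yl)-2-hydroxy-6-(methoxymethoxy)phenoxy]-1-(3,4,5-trimethoxyphenyl)propan-1-ol | COc1cc([C@H](O)[C@H](CO[Si](C)(C)C(C)(C)C)Oc2c(O)cc(C3OCCO3)cc2OCOC)cc(OC)c1OC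
F3 | step 11 | (2S,3S)-2-{[(tert-butyldimethylsilyl)oxy]methyl}-8-(methoxymethoxy)-3-(3,4,5-trimethoxyphenyl)-2,3-dihydro-1,4-benzodioxine-6-carbaldehyde | COc1cc([C@@H]2Oc3cc(C=O)cc(OCOC)c3O[C@H]2CO[Si](C)(C)C(C)(C)C)cc(OC)c1OC
F4 | step 11 | tert-butyl{[(2S,3S)-6-[2-(1,3-dioxolan-2-yl)ethenyl]-8-(methoxymethoxy)-3-(3,4,5-trimethoxyphenyl)-2,3-dihydro-1,4-benzodioxin-2-yl]methoxy}dimethylsilane (E/Z mixture, alkene geometry left open) | COc1cc([C@@H]2Oc3cc(C=CC4OCCO4)cc(OCOC)c3O[C@H]2CO[Si](C)(C)C(C)(C)C)cc(OC)c1OC
F5 | step 1 | 3-bromo-4-hydroxy-5-(methoxymethoxy)benzaldehyde | COCOc1cc(C=O)cc(Br)c1O
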